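The two pyranone rings (ring C of each half) are cut at O1–C2 and C4–C4a, so each ring A arrives as a phenol that uses its oxygen and its ortho carbon (the 1,3-related O1 and C4a). The chain C2–C3–C3′–C2′ is stored in a temporary tetrahydrofuran whose oxygen is absent from the target. The key step converts a meso bis(2-iodoaryl) tetrahydrofuran-3,4-dicarboxylate into the protected biflavanone in one flask: an anionic O→C acyl shift makes both aryl ketones, then the freed phenols displace the ether oxygen from the benzylic carbons that ring B activates. The cis ring fusion inherited from maleic anhydride fixes the meso C3/C3′ relation; the closures set both rings 2,3-trans.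

Key step: step 5

Remark: the target is the achiral meso trans,trans isomer, so racemic intermediates suffice (one enantiomer is drawn); the tetrahydrofuran intermediates are drawn with the aryl groups cis to each other and trans to the carbonyl-bearing carbons, and any other configuration at these two benzylic carbons converges in the key step.

Step 1
Reactants: 1 4-(benzyloxy)benzaldehyde; 2 4-(benzyloxy)benzyl chloride; 3 tetrahydrothiophene
Product: 5 trans-2,3-bis[4-(benzyloxy)phenyl]oxirane, via sulfonium chloride 4 (not isolated)
Conditions: 2 and 3 in MeCN, 40 °C; then 1, powdered KOH, 0 °C to rt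
Reagents that add atoms: none
Why: The sulfonium ylide formed from 4 and KOH adds reversibly to the aldehyde and the anti betaine closes fastest, so the epoxide is set trans (sulfonium-ylide epoxidation of the Johnson–Corey–Chaykovsky type), and the basic medium spares this acid-labile electron-rich epoxide.

Step 2
Reactants: 5 trans-2,3-bis[4-(benzyloxy)phenyl]oxirane; 6 maleic anhydride
Product: 7 meso-(3aR,4R,6S,6aS)-4,6-bis[4-(benzyloxy)phenyl]tetrahydro-1H,3H-furo[3,4-c]furan-1,3-dione
Conditions: 9,10-dicyanoanthracene (5 mol%), dry MeCN, blue light (ca. 420 nm), argon, rt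
Reagents that add atoms: none
Why: Electron transfer from the electron-rich epoxide to photoexcited 9,10-dicyanoanthracene should give a radical cation whose C–C bond opens, back electron transfer leaves the carbonyl ylide, and its suprafacial [3+2] dipolar cycloaddition with maleic anhydride carries the cis geometry of the dipolarophile into the cis ring fusion, which is the future meso relation of C3 and C3′.

Step 3
Reactants: 8 3-(benzyloxy)phenol
Product: 9 5-(benzyloxy)-2-iodophenol
Conditions: I2 (1.05 equiv), NaHCO3, THF/H2O, 0 °C
Reagents that add atoms: iodine, II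
Why: Electrophilic aromatic iodination of the phenoxide should go to the carbon ortho to the hydroxyl and para to the benzyloxy group, which both oxygens activate and which is less hindered than the carbon between them, as in the iodination of 3-methoxyphenol.

Step 4
Reactants: 7 meso anhydride; 9 5-(benzyloxy)-2-iodophenol (2 equiv)
Product: 10 bis[5-(benzyloxy)-2-iodophenyl] meso-(2S,3S,4R,5R)-2,5-bis[4-(benzyloxy)phenyl]tetrahydrofuran-3,4-dicarboxylate
Conditions: DCC (1.1 equiv), DMAP (10 mol%), CH2Cl2, 0 °C to rt
Reagents that add atoms: none
Why: DMAP-catalysed opening of the anhydride by the phenol gives the half ester and carbodiimide coupling of its acid gives the diester (Steglich esterification); an activated half ester can only fall back to the cis-fused anhydride, so the cis relation of the two carboxyl-bearing carbons is kept.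

Step 5
Reactants: 10 bis(2-iodoaryl) tetrahydrofuran diester
Product: 13 meso-(2S,3R,2′R,3′S)-7,7′-bis(benzyloxy)-2,2′-bis[4-(benzyloxy)phenyl]-[3,3′-bichromane]-4,4′-dione, via diketone diphenol 11 (not isolated), via hydroxy flavanone 12 (not isolated)
Conditions: n-BuLi (2.05 equiv), THF/Et2O, −100 °C; then TFA (excess), CH2Cl2, −78 to 0 °C, same flask
Reagents that add atoms: none
Why: Iodine–lithium exchange at −100 °C should outrun addition of n-BuLi to the esters, and each aryllithium attacks its own ester carbonyl through a four-membered transition state and collapses to the ketone phenoxide, so C4–C4a and C4′–C4a′ form only at the iodine-bearing carbons (anionic Fries rearrangement triggered by halogen–metal exchange, the closest known type). TFA then frees diphenol 11 and protonates the ring ether, and the phenol of each aroyl group attacks the adjacent 4-(benzyloxy)benzylic carbon from the back, the ether oxygen leaving first as the benzylic hydroxyl of 12 and then as water, so O1–C2 and O1′–C2′ form (acid-mediated cycloetherification of a benzylic ether or alcohol by a phenol, as in the closure of 2′-hydroxy-β-hydroxydihydrochalcones to flavanones). Both rings C close in the 6-exo-tet mode, or 6-exo-trig if the p-alkoxybenzyl cation is free. C3 and C3′ are not touched and keep the cis relation from step 2, which is the meso (3R,3′S) arrangement; C2 and C2′ are set by displacement with inversion, which for the drawn isomer gives 2,3-trans, and the same diequatorial trans arrangement is the thermodynamic one if the benzylic C–O bond ionises reversibly, so other benzylic epimers of 10 converge. The step needs C-acylation before any ionisation, which the order of reagents secures because no acid is present while the electron-rich ester rings could still be C-alkylated to 4-aryldihydrocoumarins, and it needs ring closure to beat loss of the C3 proton, which the low temperature and the six-membered internal delivery of the nucleophile favour.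

Step 6
Reactants: 13 tetra-O-benzyl biflavanone
Product: 14 (2S,3R,2′R,3′S)-7,7′-dihydroxy-2,2′-bis(4-hydroxyphenyl)-[3,3′-bichromane]-4,4′-dione (target, meso, 2,3-trans in both rings)
Conditions: H2 (1 atm), 10% Pd/C, EtOAc/MeOH, rt
Reagents that add atoms: none
Why: Hydrogenolysis of the four aryl benzyl ethers over Pd/C should be faster than cleavage of the cyclic benzylic C2–O1 bonds or reduction of the aryl ketones, and the neutral medium leaves C2, C3, C3′ and C2′ untouched.

Compound list
1 | 4-(benzyloxy)benzaldehyde | O=Cc1ccc(OCc2ccccc2)cc1 | starting material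
2 | 4-(benzyloxy)benzyl chloride | ClCc1ccc(OCc2ccccc2)cc1 | starting material
3 | tetrahydrothiophene | C1CCSC1 | starting material
4 | 1-[4-(benzyloxy)benzyl]tetrahydrothiophen-1-ium chloride | [Cl-].c1ccccc1COc1ccc(C[S+]2CCCC2)cc1 | intermediate (not isolated)
5 | trans-2,3-bis[4-(benzyloxy)phenyl]oxirane, racemic, (2R,3R) drawn | c1ccccc1COc1ccc(cc1)[C@H]1O[C@@H]1c1ccc(OCc2ccccc2)cc1 | intermediate
6 | maleic anhydride | O=C1OC(=O)C=C1 | starting material
7 | meso-(3aR,4R,6S,6aS)-4,6-bis[4-(benzyloxy)phenyl]tetrahydro-1H,3H-furo[3,4-c]furan-1,3-dione (cis-fused; aryl groups cis to each other, trans to the anhydride ring) | O=C1OC(=O)[C@@H]2[C@H]1[C@@H](c1ccc(OCc3ccccc3)cc1)O[C@H]2c1ccc(OCc2ccccc2)cc1 | intermediate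
8 | 3-(benzyloxy)phenol | Oc1cccc(OCc2ccccc2)c1 | starting material
9 | 5-(benzyloxy)-2-iodophenol | Oc1cc(OCc2ccccc2)ccc1I | intermediate
10 | bis[5-(benzyloxy)-2-iodophenyl] meso-(2S,3S,4R,5R)-2,5-bis[4-(benzyloxy)phenyl]tetrahydrofuran-3,4-dicarboxylate (ester groups cis) | O=C(Oc1cc(OCc2ccccc2)ccc1I)[C@@H]1[C@H](C(=O)Oc2cc(OCc3ccccc3)ccc2I)[C@@H](c2ccc(OCc3ccccc3)cc2)O[C@H]1c1ccc(OCc2ccccc2)cc1 | intermediate
11 | [meso-(2S,3S,4R,5R)-2,5-bis[4-(benzyloxy)phenyl]tetrahydrofuran-3,4-diyl]bis{[4-(benzyloxy)-2-hydroxyphenyl]methanone}, formed as its dilithium bis(phenoxide) and freed by TFA | O=C(c1ccc(OCc2ccccc2)cc1O)[C@@H]1[C@H](C(=O)c2ccc(OCc3ccccc3)cc2O)[C@@H](c2ccc(OCc3ccccc3)cc2)O[C@H]1c1ccc(OCc2ccccc2)cc1 | intermediate (not isolated)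
12 | rac-(2S,3R)-7-(benzyloxy)-2-[4-(benzyloxy)phenyl]-3-{(1S,2S)-1-[4-(benzyloxy)-2-hydroxybenzoyl]-2-[4-(benzyloxy)phenyl]-2-hydroxyethyl}-2,3-dihydro-4H-chromen-4-one | O=C1c2ccc(OCc3ccccc3)cc2O[C@H](c2ccc(OCc3ccccc3)cc2)[C@H]1[C@H](C(=O)c1ccc(OCc2ccccc2)cc1O)[C@H](O)c1ccc(OCc2ccccc2)cc1 | intermediate (not isolated)
13 | meso-(2S,3R,2′R,3′S)-7,7′-bis(benzyloxy)-2,2′-bis[4-(benzyloxy)phenyl]-[3,3′-bichromane]-4,4′-dione | O=C1c2ccc(OCc3ccccc3)cc2O[C@H](c2ccc(OCc3ccccc3)cc2)[C@H]1[C@@H]1C(=O)c2ccc(OCc3ccccc3)cc2O[C@H]1c1ccc(OCc2ccccc2)cc1 | intermediate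
14 | (2S,3R,2′R,3′S)-7,7′-dihydroxy-2,2′-bis(4-hydroxyphenyl)-[3,3′-bichromane]-4,4′-dione | O=C1c2ccc(O)cc2O[C@H](c2ccc(O)cc2)[C@H]1[C@@H]1C(=O)c2ccc(O)cc2O[C@H]1c1ccc(O)cc1 | target

Total step count: 6. Longest linear sequence: 5 (steps 1, 2, 4, 5, 6).

Steps most likely to fail

Step 5. The aryllithium may deprotonate the carbon alpha to its ester (loss of aryloxide to a ketene, epimerisation of C3/C3′) or attack the neighbouring ester instead of its own. In the acid stage the benzylic cation may lose the C3 proton (chalcone formation and re-addition, which would scramble the C3/C3′ relation) or be captured by the remote ketone oxygen. The fallback sets out from 7. N,O-Dimethylhydroxylamine opens the anhydride to the amide acid F1, which is coupled in the same flask (EDC·HCl, HOBt) with a second equivalent of the amine to the bis(N-methoxy-N-methylamide) F2. Separately, 9 with two equivalents of n-BuLi at −78 °C gives lithium 5-(benzyloxy)-2-lithiophenoxide F3, which is added to F2. The stable chelated adducts are then treated in the same flask with TFA in CH2Cl2, which releases 11 and drives the same ring switch through 12. The route is rejoined at 13, with C4–C4a and O1–C2 still made in one operation but the ketone now formed by intermolecular addition instead of an acyl shift.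

Step 2. Back electron transfer may occur before the C–C bond of the epoxide radical cation opens, the radical cation may rearrange by hydride or aryl shift to a carbonyl compound, and maleic anhydride may undergo its own photoreactions with the arenes. The fallback sets out from 1. Hydrazine hydrate gives the hydrazone F4, which is oxidised with MnO2 at low temperature to [4-(benzyloxy)phenyl]diazomethane F5. Slow addition of F5 to 1 and 6 in the presence of Rh2(OAc)4 generates the rhodium carbene, which is captured by the aldehyde oxygen to give the same carbonyl ylide without light or an epoxide. Its cycloaddition with 6 returns to the route at 7.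

Step 6. Hydrogenolysis may also cleave the benzylic C2–O1 bonds (ring opening to dihydrochalcones) or reduce the aryl ketones. The fallback sets out from 13 and goes directly to 14 by Lewis-acid debenzylation with BCl3 and pentamethylbenzene as benzyl-cation scavenger in CH2Cl2 at −78 °C, which avoids reductive conditions. No new compound is made (F0).

Further compounds
F1 | step 5 | rac-(2R,3R,4S,5S)-2,5-bis[4-(benzyloxy)phenyl]-4-[methoxy(methyl)carbamoyl]tetrahydrofuran-3-carboxylic acid | O=C(O)[C@@H]1[C@H](C(=O)N(C)OC)[C@@H](c2ccc(OCc3ccccc3)cc2)O[C@H]1c1ccc(OCc2ccccc2)cc1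
F2 | step 5 | meso-(2S,3S,4R,5R)-2,5-bis[4-(benzyloxy)phenyl]-N3,N4-dimethoxy-N3,N4-dimethyltetrahydrofuran-3,4-dicarboxamide | CON(C)C(=O)[C@@H]1[C@H](C(=O)N(C)OC)[C@@H](c2ccc(OCc3ccccc3)cc2)O[C@H]1c1ccc(OCc2ccccc2)cc1
F3 | step 5 | lithium 5-(benzyloxy)-2-lithiophenoxide | [Li]Oc1cc(OCc2ccccc2)ccc1[Li]
F4 | step 2 | (E)-[4-(benzyloxy)benzylidene]hydrazine | N/N=C/c1ccc(OCc2ccccc2)cc1
F5 | step 2 | 1-(benzyloxy)-4-(diazomethyl)benzene | [N-]=[N+]=Cc1ccc(OCc2ccccc2)cc1
F0 | step 6 | none | none
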